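**Plan**

1. Retrosynthesis: acetate ⇐ alcohol ⇐ ketone. With the ring numbered C1 (carbinol), C2 (CMe2), C3 (CH bearing the chain), C4 (C=CH2), C5 and C6 (CH2–CH2), the bonds C4–C5 and C6–C1 are cut together, leaving ethylene and an acyclic 4-alkynal. The alkynal is cut back to a C22 tetraenal, and that at its C4=C5 alkene to a farnesol-derived and a pentynol-derived half.
2. Enabling feature: C1 and C4 are 1,4-related across the quaternary C2 and the stereogenic C3. At the aldehyde/terminal-alkyne oxidation level, C1–C2–C3–C4 is therefore a 4-alkynal whose formyl C–H and C≡C can close a five-membered acylrhodacycle. Uptake of ethylene then builds the carbocycle, the C1 oxygen function and the exocyclic methylene in one catalytic [4+2] event; the only helper is the ketone oxidation level at C1, reduced in the next step.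
3. Forward order: chain first (carboalumination, B-alkyl Suzuki coupling, two-carbon Wittig extension), then the stereocentre and the gem-dimethyl carbon (conjugate alkynylation, double methylation), then the ring, then ketone reduction and acetylation.
4. Stereochemistry: C3 (R) comes from a rhodium/bisphosphine-catalysed conjugate alkynylation. C1 (S) comes from axial hydride delivery to the 2,2-dimethylcyclohexanone (equatorial OH, cis to the chain). The (E)-alkenes come from farnesol, syn-carboalumination and stereoretentive coupling.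

Key step: step 10

Remark: (R)-DTBM-SEGPHOS is written for step 7 on the assumption that it delivers the alkynyl group to the enal face that gives the (3S) product; if the sense of induction on this enal is the opposite, the (S)-ligand is used and nothing else changes.

**Step 1**
Reactants: 1 (2E,6E)-farnesol
Product: 2 (2E,6E)-farnesal
Conditions: TEMPO (10 mol %), PhI(OAc)2, CH2Cl2, rt
Reagents that add atoms: none
Why: The oxoammonium-mediated TEMPO/PhI(OAc)2 oxidation converts the allylic primary alcohol into the enal without touching or isomerising the trisubstituted alkenes, so the (2E,6E) geometry is carried over.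

**Step 2**
Reactants: 2 (2E,6E)-farnesal
Product: 3 (3E,7E)-4,8,12-trimethyltrideca-1,3,7,11-tetraene
Conditions: Ph3PCH3Br, n-BuLi, THF, −78 to 0 °C
Reagents that add atoms: methyltriphenylphosphonium bromide, C[P+](c1ccccc1)(c1ccccc1)c1ccccc1.[Br-]
Why: Wittig methylenation by the non-stabilised ylide adds the terminal CH2 at the carbonyl carbon and leaves the (E)-trisubstituted alkenes unchanged, giving the terminal 1,3-diene needed for hydroboration.

**Step 3**
Reactants: 4 pent-4-yn-1-ol
Product: 6 (E)-5-iodo-4-methylpent-4-en-1-ol, via alkenylalane 5 (not isolated)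
Conditions: Me3Al (3 equiv), Cp2ZrCl2 (0.25 equiv), CH2Cl2, 0 °C to rt; then I2, THF, −30 to 0 °C
Reagents that add atoms: trimethylaluminium, C[Al](C)C; iodine, II
Why: Negishi carboalumination adds Me–Al syn across the terminal alkyne with methyl on the internal carbon, and iodinolysis of the alkenyl–Al bond with retention gives the (E)-trisubstituted vinyl iodide, the hydroxyl being tolerated as its aluminium alkoxide.

**Step 4**
Reactants: 3 (3E,7E)-4,8,12-trimethyltrideca-1,3,7,11-tetraene; 6 (E)-5-iodo-4-methylpent-4-en-1-ol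
Product: 8 (4E,8E,12E)-4,9,13,17-tetramethyloctadeca-4,8,12,16-tetraen-1-ol, via alkylborane 7 (not isolated)
Conditions: 9-BBN, THF, 0 °C to rt; then 6, PdCl2(dppf) (5 mol %), AsPh3, Cs2CO3, DMF/H2O, rt
Reagents that add atoms: none
Why: 9-BBN hydroborates only the monosubstituted terminal alkene of the diene (boron on C1), and the primary alkylborane then undergoes B-alkyl Suzuki–Miyaura coupling with the vinyl iodide with retention of its (E) geometry, which fixes the C4=C5 alkene of 8.

**Step 5**
Reactants: 8 (4E,8E,12E)-4,9,13,17-tetramethyloctadeca-4,8,12,16-tetraen-1-ol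
Product: 9 (4E,8E,12E)-4,9,13,17-tetramethyloctadeca-4,8,12,16-tetraenal
Conditions: TEMPO (10 mol %), PhI(OAc)2, CH2Cl2, rt
Reagents that add atoms: none
Why: The TEMPO/PhI(OAc)2 oxidation stops at the aldehyde for an unhindered primary alcohol and is compatible with the four trisubstituted alkenes.

**Step 6**
Reactants: 9 (4E,8E,12E)-4,9,13,17-tetramethyloctadeca-4,8,12,16-tetraenal
Product: 10 (2E,6E,10E,14E)-6,11,15,19-tetramethylicosa-2,6,10,14,18-pentaenal
Conditions: Ph3P=CHCHO, toluene, 80 °C
Reagents that add atoms: (triphenylphosphoranylidene)acetaldehyde, O=CC=P(c1ccccc1)(c1ccccc1)c1ccccc1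
Why: The Wittig reaction of the stabilised formylmethylene ylide gives the (E)-enal under thermodynamic control and adds the two carbons that become C1 and C2 of the ring.

**Step 7**
Reactants: 10 (2E,6E,10E,14E)-6,11,15,19-tetramethylicosa-2,6,10,14,18-pentaenal; 11 (triisopropylsilyl)acetylene
Product: 12 (3S,6E,10E,14E)-6,11,15,19-tetramethyl-3-{[tri(propan-2-yl)silyl]ethynyl}icosa-6,10,14,18-tetraenal
Conditions: [Rh(OAc)(C2H4)2]2 (2.5 mol %), (R)-DTBM-SEGPHOS (6 mol %), MeOH, 40 °C
Reagents that add atoms: none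
Why: In this rhodium-catalysed asymmetric conjugate alkynylation an alkynylrhodium species adds 1,4 to the enal and methanol protonates the rhodium enolate, the bulky silyl group and ligand suppressing alkyne dimerisation while the chiral bisphosphine selects the enal face and so sets the (3S) centre, the later ring CH.

**Step 8**
Reactants: 12 (3S,6E,10E,14E)-6,11,15,19-tetramethyl-3-{[tri(propan-2-yl)silyl]ethynyl}icosa-6,10,14,18-tetraenal
Product: 14 (3S,6E,10E,14E)-2,2,6,11,15,19-hexamethyl-3-{[tri(propan-2-yl)silyl]ethynyl}icosa-6,10,14,18-tetraenal, via monomethyl aldehyde 13 (not isolated)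
Conditions: KOt-Bu (3 equiv), MeI (excess), THF, 0 °C
Reagents that add atoms: iodomethane, CI
Why: Exhaustive α-methylation of the potassium enolate (two successive enolisation/SN2 alkylations) installs the gem-dimethyl group and stops there because 14 has no α-hydrogen, while the β-stereocentre is not acidic and is retained.

**Step 9**
Reactants: 14 (3S,6E,10E,14E)-2,2,6,11,15,19-hexamethyl-3-{[tri(propan-2-yl)silyl]ethynyl}icosa-6,10,14,18-tetraenal
Product: 15 (3R,6E,10E,14E)-3-ethynyl-2,2,6,11,15,19-hexamethylicosa-6,10,14,18-tetraenal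
Conditions: Bu4NF, THF, 0 °C
Reagents that add atoms: none
Why: Fluoride-induced protodesilylation of the alkynylsilane frees the terminal alkyne, the aldehyde cannot enolise, and the stereocentre is untouched (the descriptor becomes R only through the change in substituent priorities).

**Step 10**
Reactants: 15 (3R,6E,10E,14E)-3-ethynyl-2,2,6,11,15,19-hexamethylicosa-6,10,14,18-tetraenal; 16 ethylene
Product: 17 (3R)-2,2-dimethyl-4-methylidene-3-[(3E,7E,11E)-3,8,12,16-tetramethylheptadeca-3,7,11,15-tetraen-1-yl]cyclohexan-1-one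
Conditions: [Rh(dppe)]2(BF4)2 (5 mol %), ethylene (5 bar), CH2Cl2, 25 °C
Reagents that add atoms: none
Why: Proposed new method: cationic monovalent rhodium should insert into the formyl C–H bond of 15 to give an acyl rhodium hydride, the hydride then adds syn to the tethered alkyne (H to the terminal carbon, Rh to the internal one, the only regiochemistry that gives a five-membered chelate), and the resulting acyl(alkenyl)rhodacycle of trivalent rhodium takes up ethylene by migratory insertion and closes by C–C reductive elimination. The closest known reaction type is the rhodium-catalysed [4+2] annulation of 4-alkynals with alkynes and with acrylamides, and what is new here is a simple non-chelating alkene (ethylene) as the two-carbon partner together with a terminal alkyne, the latter being a competent partner in related cationic rhodium hydroacylations. The one ring closed is the cyclohexanone, formed as a formal [4+2] of the four-carbon formyl–CMe2–CH–alkyne unit with the two ethylene carbons: insertion expands the five-membered rhodacycle to a seven-membered one and reductive elimination contracts it to the carbocycle. No stereocentre is created; the existing one is flanked by the quaternary carbon, cannot enolise and is not involved in any bond change, and the carbinol centre is set afterwards by reduction of the ketone. The step needs chemoselectivity for ethylene insertion over reductive elimination to a methylidenecyclobutanone, isomerisation to a cyclopentenone, decarbonylation, β-hydride elimination and simple hydroacylation of ethylene; ethylene under pressure in a non-coordinating solvent, its symmetry (no regiochemical question), the gem-dimethyl group (non-enolisable aldehyde, favoured chelate) and the inertness of the trisubstituted chain alkenes towards insertion should secure it.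

**Step 11**
Reactants: 17 (3R)-2,2-dimethyl-4-methylidene-3-[(3E,7E,11E)-3,8,12,16-tetramethylheptadeca-3,7,11,15-tetraen-1-yl]cyclohexan-1-one
Product: 18 (1S,3R)-2,2-dimethyl-4-methylidene-3-[(3E,7E,11E)-3,8,12,16-tetramethylheptadeca-3,7,11,15-tetraen-1-yl]cyclohexan-1-ol (achilleol A)
Conditions: NaBH4, MeOH, 0 °C
Reagents that add atoms: none
Why: In this borohydride reduction the small hydride attacks the 2,2-dimethylcyclohexanone axially, away from the axial C2 methyl group, in the chair that keeps the C3 chain equatorial, so the new hydroxyl is equatorial and cis to the chain, which is the (1S) configuration.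

**Step 12**
Reactants: 18 (1S,3R)-2,2-dimethyl-4-methylidene-3-[(3E,7E,11E)-3,8,12,16-tetramethylheptadeca-3,7,11,15-tetraen-1-yl]cyclohexan-1-ol
Product: 19 (1S,3R)-2,2-dimethyl-4-methylidene-3-[(3E,7E,11E)-3,8,12,16-tetramethylheptadeca-3,7,11,15-tetraen-1-yl]cyclohexyl acetate
Conditions: Ac2O, pyridine, DMAP (cat.), CH2Cl2, rt
Reagents that add atoms: acetic anhydride, CC(=O)OC(C)=O
Why: DMAP-catalysed acylation of the secondary alcohol with acetic anhydride proceeds with retention at C1 and gives the target acetate.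

**Compound list**

1 | (2E,6E)-farnesol | OC/C=C(\C)CC/C=C(\C)CCC=C(C)C | starting material
2 | (2E,6E)-farnesal | O=C/C=C(\C)CC/C=C(\C)CCC=C(C)C | intermediate
3 | (3E,7E)-4,8,12-trimethyltrideca-1,3,7,11-tetraene | C=C/C=C(\C)CC/C=C(\C)CCC=C(C)C | intermediate
4 | pent-4-yn-1-ol | C#CCCCO | starting material
5 | dimethyl[(1E)-5-(dimethylalumanyloxy)-2-methylpent-1-en-1-yl]alumane (alkenylalane) | C[Al](C)OCCC/C(C)=C/[Al](C)C | intermediate
6 | (E)-5-iodo-4-methylpent-4-en-1-ol | OCCC/C(C)=C/I | intermediate
7 | 9-[(3E,7E)-4,8,12-trimethyltrideca-3,7,11-trien-1-yl]-9-borabicyclo[3.3.1]nonane (alkylborane) | CC(C)=CCC/C(C)=C/CC/C(C)=C/CCB1C2CCCC1CCC2 | intermediate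
8 | (4E,8E,12E)-4,9,13,17-tetramethyloctadeca-4,8,12,16-tetraen-1-ol | OCCC/C(C)=C/CC/C=C(\C)CC/C=C(\C)CCC=C(C)C | intermediate
9 | (4E,8E,12E)-4,9,13,17-tetramethyloctadeca-4,8,12,16-tetraenal | O=CCC/C(C)=C/CC/C=C(\C)CC/C=C(\C)CCC=C(C)C | intermediate
10 | (2E,6E,10E,14E)-6,11,15,19-tetramethylicosa-2,6,10,14,18-pentaenal | O=C/C=C/CC/C(C)=C/CC/C=C(\C)CC/C=C(\C)CCC=C(C)C | intermediate
11 | (triisopropylsilyl)acetylene | C#C[Si](C(C)C)(C(C)C)C(C)C | starting material
12 | (3S,6E,10E,14E)-6,11,15,19-tetramethyl-3-{[tri(propan-2-yl)silyl]ethynyl}icosa-6,10,14,18-tetraenal | O=CC[C@@H](C#C[Si](C(C)C)(C(C)C)C(C)C)CC/C(C)=C/CC/C=C(\C)CC/C=C(\C)CCC=C(C)C | intermediate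
13 | (3S,6E,10E,14E)-2,6,11,15,19-pentamethyl-3-{[tri(propan-2-yl)silyl]ethynyl}icosa-6,10,14,18-tetraenal (both C2 epimers; monomethyl aldehyde) | O=CC(C)[C@@H](C#C[Si](C(C)C)(C(C)C)C(C)C)CC/C(C)=C/CC/C=C(\C)CC/C=C(\C)CCC=C(C)C | intermediate
14 | (3S,6E,10E,14E)-2,2,6,11,15,19-hexamethyl-3-{[tri(propan-2-yl)silyl]ethynyl}icosa-6,10,14,18-tetraenal | O=CC(C)(C)[C@@H](C#C[Si](C(C)C)(C(C)C)C(C)C)CC/C(C)=C/CC/C=C(\C)CC/C=C(\C)CCC=C(C)C | intermediate
15 | (3R,6E,10E,14E)-3-ethynyl-2,2,6,11,15,19-hexamethylicosa-6,10,14,18-tetraenal | O=CC(C)(C)[C@@H](C#C)CC/C(C)=C/CC/C=C(\C)CC/C=C(\C)CCC=C(C)C | intermediate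
16 | ethylene | C=C | starting material
17 | (3R)-2,2-dimethyl-4-methylidene-3-[(3E,7E,11E)-3,8,12,16-tetramethylheptadeca-3,7,11,15-tetraen-1-yl]cyclohexan-1-one | C=C1CCC(=O)C(C)(C)[C@@H]1CC/C(C)=C/CC/C=C(\C)CC/C=C(\C)CCC=C(C)C | intermediate
18 | (1S,3R)-2,2-dimethyl-4-methylidene-3-[(3E,7E,11E)-3,8,12,16-tetramethylheptadeca-3,7,11,15-tetraen-1-yl]cyclohexan-1-ol (achilleol A) | C=C1CC[C@H](O)C(C)(C)[C@@H]1CC/C(C)=C/CC/C=C(\C)CC/C=C(\C)CCC=C(C)C | intermediate
19 | (1S,3R)-2,2-dimethyl-4-methylidene-3-[(3E,7E,11E)-3,8,12,16-tetramethylheptadeca-3,7,11,15-tetraen-1-yl]cyclohexyl acetate | C=C1CC[C@H](OC(C)=O)C(C)(C)[C@@H]1CC/C(C)=C/CC/C=C(\C)CC/C=C(\C)CCC=C(C)C | target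

**Totals and risks**

Total step count: 12. Longest linear sequence: 11 steps (steps 1, 2 and 4 to 12, from 1); step 3 is the side branch.

Step 10 (bears the label "Proposed new method:"). Ethylene insertion into the acylrhodacycle may be slower than reductive elimination to the four-membered ketone, isomerisation to a cyclopentenone, β-hydride elimination after insertion, or oligomerisation of the terminal alkyne. The fallback uses known chemistry, sets out from 15 and comes back at 17. CH2=CHMgBr (2.5 equiv, THF, −78 to 0 °C; the first equivalent is spent on the acetylenic C–H) adds to the aldehyde to give the vinyl carbinol (5R,8E,12E,16E)-5-ethynyl-4,4,8,13,17,21-hexamethyldocosa-1,8,12,16,20-pentaen-3-ol F1 as both C3 epimers. Dess–Martin oxidation gives the alkynyl vinyl ketone (5R,8E,12E,16E)-5-ethynyl-4,4,8,13,17,21-hexamethyldocosa-1,8,12,16,20-pentaen-3-one F2. Tin hydride-mediated radical enyne cyclisation (Bu3SnH, AIBN, benzene, 80 °C, slow addition at high dilution) follows: the stannyl radical adds to the terminal alkyne carbon and the alkenyl radical closes onto the enone terminus in the 6-endo mode. Any 5-exo radical ring-expands in the Dowd–Beckwith manner to the same constitution, because the two ring CH2 groups are equivalent. This gives the stannylmethylidene ketone (3S)-2,2-dimethyl-3-[(3E,7E,11E)-3,8,12,16-tetramethylheptadeca-3,7,11,15-tetraen-1-yl]-4-[(tributylstannyl)methylidene]cyclohexan-1-one F3. Protodestannylation (HCl, 1 equiv, CH2Cl2, −20 °C) then gives 17.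

Step 8. Aldol self-condensation and O-methylation of the aldehyde enolate may compete with C-methylation, and the second methylation may stay incomplete. The fallback moves the alkylations to the ester oxidation level, sets out from 12 and comes back at 14. Pinnick oxidation (NaClO2, NaH2PO4, 2-methylbut-2-ene in large excess, t-BuOH/H2O) gives (3S,6E,10E,14E)-6,11,15,19-tetramethyl-3-{[tri(propan-2-yl)silyl]ethynyl}icosa-6,10,14,18-tetraenoic acid F4. Me3SiCHN2 in MeOH/toluene gives the methyl ester, methyl (3S,6E,10E,14E)-6,11,15,19-tetramethyl-3-{[tri(propan-2-yl)silyl]ethynyl}icosa-6,10,14,18-tetraenoate F5. Two successive enolate alkylations (LiN(i-Pr)2, MeI, THF, −78 °C, twice) give methyl (3S,6E,10E,14E)-2,2,6,11,15,19-hexamethyl-3-{[tri(propan-2-yl)silyl]ethynyl}icosa-6,10,14,18-tetraenoate F6. Reduction of the hindered ester with i-Bu2AlH (CH2Cl2, −78 °C) gives 14.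

Step 7. The facial selectivity may be insufficient on this polyunsaturated enal, and alkyne dimerisation or 1,2-addition may compete. The fallback builds the stereocentre and the gem-dimethyl carbon together by enamine catalysis, sets out from 9 and comes back at 15, so that steps 6 to 9 are bypassed. Henry reaction of 9 with nitromethane (cat. base) and dehydration (MsCl, Et3N) give the nitroalkene (1E,5E,9E,13E)-5,10,14,18-tetramethyl-1-nitrononadeca-1,5,9,13,17-pentaene F7. Organocatalytic Michael addition of isobutyraldehyde (1-[(1S,2S)-2-aminocyclohexyl]-3-[3,5-bis(trifluoromethyl)phenyl]thiourea, or its enantiomer as required for the (3S) adduct, CH2Cl2, rt) gives the nitro aldehyde (3S,6E,10E,14E)-2,2,6,11,15,19-hexamethyl-3-(nitromethyl)icosa-6,10,14,18-tetraenal F8. NaBH4 in MeOH gives the nitro alcohol (3S,6E,10E,14E)-2,2,6,11,15,19-hexamethyl-3-(nitromethyl)icosa-6,10,14,18-tetraen-1-ol F9. Nef reaction (NaOMe, MeOH; then aqueous TiCl3 buffered with NH4OAc) gives the hydroxy aldehyde, which closes to the lactol (3S)-4,4-dimethyl-3-[(3E,7E,11E)-3,8,12,16-tetramethylheptadeca-3,7,11,15-tetraen-1-yl]oxolan-2-ol F10. Ohira–Bestmann homologation (dimethyl (1-diazo-2-oxopropyl)phosphonate, K2CO3, MeOH) gives the alkynol (3R,6E,10E,14E)-3-ethynyl-2,2,6,11,15,19-hexamethylicosa-6,10,14,18-tetraen-1-ol F11. TEMPO/PhI(OAc)2 oxidation gives 15.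

**Further compounds**

F1 | step 10 | (5R,8E,12E,16E)-5-ethynyl-4,4,8,13,17,21-hexamethyldocosa-1,8,12,16,20-pentaen-3-ol (both C3 epimers) | C=CC(O)C(C)(C)[C@@H](C#C)CC/C(C)=C/CC/C=C(\C)CC/C=C(\C)CCC=C(C)C
F2 | step 10 | (5R,8E,12E,16E)-5-ethynyl-4,4,8,13,17,21-hexamethyldocosa-1,8,12,16,20-pentaen-3-one | C=CC(=O)C(C)(C)[C@@H](C#C)CC/C(C)=C/CC/C=C(\C)CC/C=C(\C)CCC=C(C)C
F3 | step 10 | (3S)-2,2-dimethyl-3-[(3E,7E,11E)-3,8,12,16-tetramethylheptadeca-3,7,11,15-tetraen-1-yl]-4-[(tributylstannyl)methylidene]cyclohexan-1-one (E/Z mixture) | CCCC[Sn](CCCC)(CCCC)C=C1CCC(=O)C(C)(C)[C@@H]1CC/C(C)=C/CC/C=C(\C)CC/C=C(\C)CCC=C(C)C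
F4 | step 8 | (3S,6E,10E,14E)-6,11,15,19-tetramethyl-3-{[tri(propan-2-yl)silyl]ethynyl}icosa-6,10,14,18-tetraenoic acid | OC(=O)C[C@@H](C#C[Si](C(C)C)(C(C)C)C(C)C)CC/C(C)=C/CC/C=C(\C)CC/C=C(\C)CCC=C(C)C
F5 | step 8 | methyl (3S,6E,10E,14E)-6,11,15,19-tetramethyl-3-{[tri(propan-2-yl)silyl]ethynyl}icosa-6,10,14,18-tetraenoate | COC(=O)C[C@@H](C#C[Si](C(C)C)(C(C)C)C(C)C)CC/C(C)=C/CC/C=C(\C)CC/C=C(\C)CCC=C(C)C
F6 | step 8 | methyl (3S,6E,10E,14E)-2,2,6,11,15,19-hexamethyl-3-{[tri(propan-2-yl)silyl]ethynyl}icosa-6,10,14,18-tetraenoate | COC(=O)C(C)(C)[C@@H](C#C[Si](C(C)C)(C(C)C)C(C)C)CC/C(C)=C/CC/C=C(\C)CC/C=C(\C)CCC=C(C)C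
F7 | step 7 | (1E,5E,9E,13E)-5,10,14,18-tetramethyl-1-nitrononadeca-1,5,9,13,17-pentaene | [O-][N+](=O)/C=C/CC/C(C)=C/CC/C=C(\C)CC/C=C(\C)CCC=C(C)C
F8 | step 7 | (3S,6E,10E,14E)-2,2,6,11,15,19-hexamethyl-3-(nitromethyl)icosa-6,10,14,18-tetraenal | O=CC(C)(C)[C@@H](C[N+](=O)[O-])CC/C(C)=C/CC/C=C(\C)CC/C=C(\C)CCC=C(C)C
F9 | step 7 | (3S,6E,10E,14E)-2,2,6,11,15,19-hexamethyl-3-(nitromethyl)icosa-6,10,14,18-tetraen-1-ol | OCC(C)(C)[C@@H](C[N+](=O)[O-])CC/C(C)=C/CC/C=C(\C)CC/C=C(\C)CCC=C(C)C
F10 | step 7 | (3S)-4,4-dimethyl-3-[(3E,7E,11E)-3,8,12,16-tetramethylheptadeca-3,7,11,15-tetraen-1-yl]oxolan-2-ol (both anomers) | OC1OCC(C)(C)[C@@H]1CC/C(C)=C/CC/C=C(\C)CC/C=C(\C)CCC=C(C)C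
F11 | step 7 | (3R,6E,10E,14E)-3-ethynyl-2,2,6,11,15,19-hexamethylicosa-6,10,14,18-tetraen-1-ol | OCC(C)(C)[C@@H](C#C)CC/C(C)=C/CC/C=C(\C)CC/C=C(\C)CCC=C(C)C
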